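**Strategy.** The route rests on disconnecting the bond between C2b of the resorcinol ring (cyclobuta[a]indene numbering; the carbon meta to both oxygens, hence not nucleophilic and best served by a halide) and the benzylic cyclobutane carbon C2a. An intramolecular reductive Heck reaction of an (S)-3-(2-bromobenzyl)-1-arylcyclobutene forms this bond, closes the five-membered ring and, by syn-carbopalladation and stereoretentive hydride transfer, sets C2a and C2 from the single stereocentre C7a. The step exploits the strained cyclobutene C2=C2a and the quaternary CMe2 carbon C1, which leaves the alkylpalladium no syn β-hydrogen. The precursor comes from a Claisen-derived allylarene by keteniminium [2+2] cycloaddition and Negishi coupling; the prenyl group follows.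

Key step: step 9

Remark on the chemistry: the enantiomer of amide 8 that gives the (S)-cyclobutanone in step 5 is meant. The sense of induction has to be established on the first batch, and the two enantiomers are equally available.

Step 1
Reactants: 1 3-bromo-5-methoxyphenol; 2 3-bromoprop-1-ene (allyl bromide)
Product: 3 1-bromo-3-methoxy-5-(prop-2-en-1-yloxy)benzene
Conditions: K2CO3, acetone, reflux
Reagents that add atoms: none
Why: Williamson ether synthesis, the phenoxide being alkylated by the primary allylic bromide; no stereocentre is involved.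

Step 2
Reactants: 3 1-bromo-3-methoxy-5-(prop-2-en-1-yloxy)benzene
Product: 4 3-bromo-5-methoxy-2-(prop-2-en-1-yl)phenol
Conditions: PhNEt2, 190 °C
Reagents that add atoms: none
Why: Aromatic Claisen rearrangement; migration should favour the ortho carbon next to bromine and para to methoxy (the usual preference for a meta acceptor combined with a meta donor), and the minor isomer with the allyl group between the two oxygens is removed by chromatography.

Step 3
Reactants: 4 3-bromo-5-methoxy-2-(prop-2-en-1-yl)phenol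
Product: 5 [3-bromo-5-methoxy-2-(prop-2-en-1-yl)phenoxy]triisopropylsilane
Conditions: TIPSCl, imidazole, DMF, 40 °C
Reagents that add atoms: chlorotriisopropylsilane CC(C)[Si](Cl)(C(C)C)C(C)C
Why: Silylation of the phenol; the bulky, weakly basic TIPS ether oxygen should not take part in the cationic cycloaddition of step 5 and later shields the ring position between the two oxygens.

Step 4
Reactants: 6 trans-2,5-dimethylpyrrolidine (one enantiomer); 7 2-methylpropanoyl chloride
Product: 8 1-(trans-2,5-dimethylpyrrolidin-1-yl)-2-methylpropan-1-one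
Conditions: aq. NaOH, CH2Cl2, 0 → 23 °C
Reagents that add atoms: none
Why: Schotten–Baumann N-acylation; the two stereocentres of the C2-symmetric auxiliary are untouched.

Step 5
Reactants: 8 1-(trans-2,5-dimethylpyrrolidin-1-yl)-2-methylpropan-1-one (the enantiomer that gives (S)-11); 5 [3-bromo-5-methoxy-2-(prop-2-en-1-yl)phenoxy]triisopropylsilane
Product: 11 (3S)-3-{[2-bromo-4-methoxy-6-(triisopropylsilyloxy)phenyl]methyl}-2,2-dimethylcyclobutan-1-one, via keteniminium triflate 9 (not isolated), via cyclobutaniminium triflate 10 (not isolated)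
Conditions: 8, Tf2O, 2,4,6-collidine, ClCH2CH2Cl, −20 → 23 °C; then 5, 80 °C; then aq. NaHCO3, 23 °C
Reagents that add atoms: water O
Why: Keteniminium–alkene [2+2] cycloaddition followed by iminium hydrolysis: the electrophilic central carbon bonds to the terminal CH2 and the CMe2 carbon to the internal alkene carbon, which gives the 2,2-dimethyl-3-substituted ketone, and the C2-symmetric pyrrolidine differentiates the two alkene faces to set C3 as (S) (auxiliary control).

Step 6
Reactants: 12 4-bromobenzene-1,2-diol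
Product: 13 4-bromo-1,2-bis(tert-butyldimethylsilyloxy)benzene
Conditions: TBSCl, imidazole, DMF, 23 °C
Reagents that add atoms: tert-butylchlorodimethylsilane CC(C)(C)[Si](C)(C)Cl
Why: Double silylation of the catechol; the TBS ethers tolerate aryllithium formation and are removed by fluoride at the end.

Step 7
Reactants: 11 (3S)-3-{[2-bromo-4-methoxy-6-(triisopropylsilyloxy)phenyl]methyl}-2,2-dimethylcyclobutan-1-one
Product: 15 (3S)-3-{[2-bromo-4-methoxy-6-(triisopropylsilyloxy)phenyl]methyl}-4,4-dimethylcyclobut-1-en-1-yl trifluoromethanesulfonate, via potassium enolate 14 (not isolated)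
Conditions: KN(SiMe3)2, THF, −78 °C; then PhNTf2, −78 → 0 °C
Reagents that add atoms: N-phenylbis(trifluoromethanesulfonimide) O=S(=O)(N(c1ccccc1)S(=O)(=O)C(F)(F)F)C(F)(F)F
Why: Kinetic enolisation can occur only at the CH2 carbon (the other α-carbon is quaternary), so O-sulfonylation of the enolate should give a single enol triflate; the C3 stereocentre is not involved.

Step 8
Reactants: 13 4-bromo-1,2-bis(tert-butyldimethylsilyloxy)benzene; 15 (3S)-3-{[2-bromo-4-methoxy-6-(triisopropylsilyloxy)phenyl]methyl}-4,4-dimethylcyclobut-1-en-1-yl trifluoromethanesulfonate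
Product: 18 (3S)-1-[3,4-bis(tert-butyldimethylsilyloxy)phenyl]-3-{[2-bromo-4-methoxy-6-(triisopropylsilyloxy)phenyl]methyl}-4,4-dimethylcyclobut-1-ene, via aryllithium 16 (not isolated), via arylzinc chloride 17 (not isolated)
Conditions: 13, n-BuLi, THF, −78 °C; ZnCl2, −78 → 0 °C; then 15, Pd(PPh3)4 (5 mol %), 23 °C
Reagents that add atoms: none
Why: Negishi coupling; zerovalent palladium should insert into the alkenyl triflate at room temperature far faster than into the ortho-substituted, electron-rich aryl bromide, so the arylzinc is coupled at the cyclobutene carbon only and the stereocentre is unchanged.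

Step 9
Reactants: 18 (3S)-1-[3,4-bis(tert-butyldimethylsilyloxy)phenyl]-3-{[2-bromo-4-methoxy-6-(triisopropylsilyloxy)phenyl]methyl}-4,4-dimethylcyclobut-1-ene
Product: 19 (2S,2aR,7aS)-2-[3,4-bis(tert-butyldimethylsilyloxy)phenyl]-4-methoxy-1,1-dimethyl-6-(triisopropylsilyloxy)-2,2a,7,7a-tetrahydro-1H-cyclobuta[a]indene
Conditions: Pd(OAc)2 (10 mol %), PPh3 (20 mol %), HCO2Na, n-Bu4NCl, anhydrous DMF, 80 °C
Reagents that add atoms: none
Why: Zerovalent palladium inserts into the C–Br bond at the ring carbon meta to both oxygens, and the arylpalladium adds syn across the strained trisubstituted cyclobutene, forming the aryl–C2a bond and a tertiary benzylic C2–Pd bond; formate then replaces bromide, loses CO2, and the hydride is transferred to C2 with retention (intramolecular reductive Heck reaction, closest to formate-terminated Heck cyclisations onto norbornenes and trisubstituted alkenes). The cyclopentane ring closes in the 5-exo-trig mode. C2a is set by the C7a stereocentre, because the two-atom tether lets the aryl group reach only the cyclobutene face that carries the benzylic CH2, so the ring fusion must be cis. C2 is set by the syn course of insertion plus retentive hydride transfer, which places H on the concave face and the catechol ring on the convex face, trans to the new aryl bond; hydrogenation or radical hydrogen transfer from the open face would give the opposite arrangement. The step needs cyclisation to outrun direct formate reduction of the arylpalladium and needs the alkylpalladium to persist: the first is secured by the intramolecular, strain-releasing insertion and sparingly soluble HCO2Na, the second by the absence of any syn β-hydrogen (H on C2a is anti to palladium and C1 is the quaternary CMe2 carbon).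

Step 10
Reactants: 19 (2S,2aR,7aS)-2-[3,4-bis(tert-butyldimethylsilyloxy)phenyl]-4-methoxy-1,1-dimethyl-6-(triisopropylsilyloxy)-2,2a,7,7a-tetrahydro-1H-cyclobuta[a]indene
Product: 20 (2S,2aR,7aS)-3-bromo-2-[3,4-bis(tert-butyldimethylsilyloxy)phenyl]-4-methoxy-1,1-dimethyl-6-(triisopropylsilyloxy)-2,2a,7,7a-tetrahydro-1H-cyclobuta[a]indene
Conditions: NBS, MeCN, 0 °C, dark
Reagents that add atoms: N-bromosuccinimide O=C1CCC(=O)N1Br
Why: Electrophilic aromatic bromination of the resorcinol-type ring at C3, para to the silyloxy group and ortho to methoxy; the position between the two oxygens is shielded by the TIPS group and the bis-silylated catechol ring is much less activated.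

Step 11
Reactants: 20 (2S,2aR,7aS)-3-bromo-2-[3,4-bis(tert-butyldimethylsilyloxy)phenyl]-4-methoxy-1,1-dimethyl-6-(triisopropylsilyloxy)-2,2a,7,7a-tetrahydro-1H-cyclobuta[a]indene; 21 1-bromo-3-methylbut-2-ene (prenyl bromide)
Product: 24 (2S,2aR,7aS)-2-[3,4-bis(tert-butyldimethylsilyloxy)phenyl]-4-methoxy-1,1-dimethyl-3-(3-methylbut-2-en-1-yl)-6-(triisopropylsilyloxy)-2,2a,7,7a-tetrahydro-1H-cyclobuta[a]indene, via aryllithium 22 (not isolated), via arylcopper 23 (not isolated)
Conditions: n-BuLi, THF, −78 °C; CuBr·SMe2, −78 → −40 °C; then 21, −40 → 0 °C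
Reagents that add atoms: none
Why: Bromine–lithium exchange, transmetalation to the arylcopper and copper-mediated allylic substitution at the primary carbon of prenyl bromide (α-attack favoured because the γ-carbon is fully substituted); the stereocentres are untouched.

Step 12
Reactants: 24 (2S,2aR,7aS)-2-[3,4-bis(tert-butyldimethylsilyloxy)phenyl]-4-methoxy-1,1-dimethyl-3-(3-methylbut-2-en-1-yl)-6-(triisopropylsilyloxy)-2,2a,7,7a-tetrahydro-1H-cyclobuta[a]indene
Product: 25 4-[(2S,2aR,7aS)-6-hydroxy-4-methoxy-1,1-dimethyl-3-(3-methylbut-2-en-1-yl)-2,2a,7,7a-tetrahydro-1H-cyclobuta[a]inden-2-yl]benzene-1,2-diol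
Conditions: n-Bu4NF, AcOH, THF (degassed), 0 → 23 °C
Reagents that add atoms: none
Why: Fluoride cleavage of the three aryl silyl ethers under acetic acid buffering, which should keep the catechol from oxidising and leave the prenyl alkene and the methyl ether untouched.

**Compound list**

1 | 3-bromo-5-methoxyphenol | COc1cc(O)cc(Br)c1 | starting material
2 | 3-bromoprop-1-ene (allyl bromide) | C=CCBr | starting material
3 | 1-bromo-3-methoxy-5-(prop-2-en-1-yloxy)benzene | COc1cc(OCC=C)cc(Br)c1 | intermediate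
4 | 3-bromo-5-methoxy-2-(prop-2-en-1-yl)phenol | COc1cc(O)c(CC=C)c(Br)c1 | intermediate
5 | [3-bromo-5-methoxy-2-(prop-2-en-1-yl)phenoxy]triisopropylsilane | COc1cc(O[Si](C(C)C)(C(C)C)C(C)C)c(CC=C)c(Br)c1 | intermediate
6 | trans-2,5-dimethylpyrrolidine (one enantiomer; hand of the auxiliary not drawn here or in 8–10) | CC1CCC(C)N1 | starting material
7 | 2-methylpropanoyl chloride | CC(C)C(=O)Cl | starting material
8 | 1-(trans-2,5-dimethylpyrrolidin-1-yl)-2-methylpropan-1-one | CC1CCC(C)N1C(=O)C(C)C | intermediate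
9 | trans-2,5-dimethyl-1-(2-methylprop-1-en-1-ylidene)pyrrolidinium triflate (keteniminium salt) | CC1CCC(C)[N+]1=C=C(C)C.[O-]S(=O)(=O)C(F)(F)F | intermediate
10 | 1-[(3S)-3-{[2-bromo-4-methoxy-6-(triisopropylsilyloxy)phenyl]methyl}-2,2-dimethylcyclobutylidene]-trans-2,5-dimethylpyrrolidinium triflate | CC1CCC(C)[N+]1=C1C[C@H](Cc2c(Br)cc(OC)cc2O[Si](C(C)C)(C(C)C)C(C)C)C1(C)C.[O-]S(=O)(=O)C(F)(F)F | intermediate
11 | (3S)-3-{[2-bromo-4-methoxy-6-(triisopropylsilyloxy)phenyl]methyl}-2,2-dimethylcyclobutan-1-one | O=C1C[C@H](Cc2c(Br)cc(OC)cc2O[Si](C(C)C)(C(C)C)C(C)C)C1(C)C | intermediate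
12 | 4-bromobenzene-1,2-diol | Oc1ccc(Br)cc1O | starting material
13 | 4-bromo-1,2-bis(tert-butyldimethylsilyloxy)benzene | CC(C)(C)[Si](C)(C)Oc1ccc(Br)cc1O[Si](C)(C)C(C)(C)C | intermediate
14 | potassium (3S)-3-{[2-bromo-4-methoxy-6-(triisopropylsilyloxy)phenyl]methyl}-4,4-dimethylcyclobut-1-en-1-olate | [K+].[O-]C1=C[C@H](Cc2c(Br)cc(OC)cc2O[Si](C(C)C)(C(C)C)C(C)C)C1(C)C | intermediate
15 | (3S)-3-{[2-bromo-4-methoxy-6-(triisopropylsilyloxy)phenyl]methyl}-4,4-dimethylcyclobut-1-en-1-yl trifluoromethanesulfonate | FC(F)(F)S(=O)(=O)OC1=C[C@H](Cc2c(Br)cc(OC)cc2O[Si](C(C)C)(C(C)C)C(C)C)C1(C)C | intermediate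
16 | [3,4-bis(tert-butyldimethylsilyloxy)phenyl]lithium | CC(C)(C)[Si](C)(C)Oc1ccc([Li])cc1O[Si](C)(C)C(C)(C)C | intermediate
17 | [3,4-bis(tert-butyldimethylsilyloxy)phenyl]zinc chloride | CC(C)(C)[Si](C)(C)Oc1ccc([Zn]Cl)cc1O[Si](C)(C)C(C)(C)C | intermediate
18 | (3S)-1-[3,4-bis(tert-butyldimethylsilyloxy)phenyl]-3-{[2-bromo-4-methoxy-6-(triisopropylsilyloxy)phenyl]methyl}-4,4-dimethylcyclobut-1-ene | CC(C)(C)[Si](C)(C)Oc1ccc(cc1O[Si](C)(C)C(C)(C)C)C1=C[C@H](Cc2c(Br)cc(OC)cc2O[Si](C(C)C)(C(C)C)C(C)C)C1(C)C | intermediate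
19 | (2S,2aR,7aS)-2-[3,4-bis(tert-butyldimethylsilyloxy)phenyl]-4-methoxy-1,1-dimethyl-6-(triisopropylsilyloxy)-2,2a,7,7a-tetrahydro-1H-cyclobuta[a]indene | COc1cc(O[Si](C(C)C)(C(C)C)C(C)C)c2c(c1)[C@@H]1[C@H](C2)C(C)(C)[C@H]1c1ccc(O[Si](C)(C)C(C)(C)C)c(O[Si](C)(C)C(C)(C)C)c1 | intermediate
20 | (2S,2aR,7aS)-3-bromo-2-[3,4-bis(tert-butyldimethylsilyloxy)phenyl]-4-methoxy-1,1-dimethyl-6-(triisopropylsilyloxy)-2,2a,7,7a-tetrahydro-1H-cyclobuta[a]indene | COc1cc(O[Si](C(C)C)(C(C)C)C(C)C)c2c(c1Br)[C@@H]1[C@H](C2)C(C)(C)[C@H]1c1ccc(O[Si](C)(C)C(C)(C)C)c(O[Si](C)(C)C(C)(C)C)c1 | intermediate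
21 | 1-bromo-3-methylbut-2-ene (prenyl bromide) | CC(C)=CCBr | starting material
22 | aryllithium from 20 (lithium in place of bromine at C3) | COc1cc(O[Si](C(C)C)(C(C)C)C(C)C)c2c(c1[Li])[C@@H]1[C@H](C2)C(C)(C)[C@H]1c1ccc(O[Si](C)(C)C(C)(C)C)c(O[Si](C)(C)C(C)(C)C)c1 | intermediate
23 | arylcopper from 22 (copper in place of lithium at C3) | COc1cc(O[Si](C(C)C)(C(C)C)C(C)C)c2c(c1[Cu])[C@@H]1[C@H](C2)C(C)(C)[C@H]1c1ccc(O[Si](C)(C)C(C)(C)C)c(O[Si](C)(C)C(C)(C)C)c1 | intermediate
24 | (2S,2aR,7aS)-2-[3,4-bis(tert-butyldimethylsilyloxy)phenyl]-4-methoxy-1,1-dimethyl-3-(3-methylbut-2-en-1-yl)-6-(triisopropylsilyloxy)-2,2a,7,7a-tetrahydro-1H-cyclobuta[a]indene | COc1cc(O[Si](C(C)C)(C(C)C)C(C)C)c2c(c1CC=C(C)C)[C@@H]1[C@H](C2)C(C)(C)[C@H]1c1ccc(O[Si](C)(C)C(C)(C)C)c(O[Si](C)(C)C(C)(C)C)c1 | intermediate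
25 | 4-[(2S,2aR,7aS)-6-hydroxy-4-methoxy-1,1-dimethyl-3-(3-methylbut-2-en-1-yl)-2,2a,7,7a-tetrahydro-1H-cyclobuta[a]inden-2-yl]benzene-1,2-diol | COc1cc(O)c2c(c1CC=C(C)C)[C@@H]1[C@H](C2)C(C)(C)[C@H]1c1ccc(O)c(O)c1 | target

**Step count and risks**

Total steps: 12. Longest linear sequence: 10 (steps 1, 2, 3, 5, 7, 8, 9, 10, 11, 12).

Step 9 (key step). The arylpalladium may be reduced by formate before it inserts (hydrodebromination), or the phenolic TBS groups may be lost to formate in hot DMF. Fallback: setting out from 18, bromine–lithium exchange (t-BuLi, THF, −100 °C) should give the aryllithium F1, trapped at once with 2-isopropoxy-4,4,5,5-tetramethyl-1,3,2-dioxaborolane as the pinacol boronate F2. [Rh(OH)(cod)]2 in dioxane/water at 60 °C should then transmetalate, add aryl–rhodium syn across the cyclobutene and protonate the benzylic rhodium with retention. This forms the same bond with the same configuration at C2 and C2a and comes back to the route at 19.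

Step 5. The auxiliary may discriminate the alkene faces poorly, because the new stereocentre is remote from nitrogen; the keteniminium ion may also attack the electron-rich ring. Fallback: setting out from 5, the same cycloaddition run with commercially available N,N,2-trimethylpropanamide (Tf2O, 2,4,6-collidine; then 5; then aq. NaHCO3) should give, by way of tetramethylketeniminium triflate F3 and the racemic cyclobutaniminium triflate F4, the racemic ketone F5. Corey–Bakshi–Shibata reduction with the (S)-methyl oxazaborolidine catalyst and BH3·SMe2 is catalyst-controlled (CMe2 is the large group, so the carbinol carbon becomes R), and the two ketone enantiomers should give the diastereomeric (1R,3S)-alcohol F6 and (1R,3R)-alcohol F7, separable on silica. Dess–Martin oxidation of F6 comes back to the route at 11.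

Step 11. The aryl-metal may attack prenyl bromide at the γ-carbon (reverse-prenyl product), or the hindered aryl-metal may be protonated before it couples. Fallback: setting out from 20, Stille coupling with allyltributylstannane (Pd(P(t-Bu)3)2, dioxane, 80 °C, no fluoride) should give the 3-allyl compound F8. Cross-metathesis with excess 2-methylbut-2-ene (second-generation Grubbs catalyst, CH2Cl2, 40 °C) should convert the allyl into the prenyl group and come back to the route at 24.

**Further compounds**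

F1 | step 9 | aryllithium from 18 (lithium in place of bromine) | CC(C)(C)[Si](C)(C)Oc1ccc(cc1O[Si](C)(C)C(C)(C)C)C1=C[C@H](Cc2c([Li])cc(OC)cc2O[Si](C(C)C)(C(C)C)C(C)C)C1(C)C
F2 | step 9 | (3S)-1-[3,4-bis(tert-butyldimethylsilyloxy)phenyl]-3-{[4-methoxy-2-(4,4,5,5-tetramethyl-1,3,2-dioxaborolan-2-yl)-6-(triisopropylsilyloxy)phenyl]methyl}-4,4-dimethylcyclobut-1-ene | CC(C)(C)[Si](C)(C)Oc1ccc(cc1O[Si](C)(C)C(C)(C)C)C1=C[C@H](Cc2c(B3OC(C)(C)C(C)(C)O3)cc(OC)cc2O[Si](C(C)C)(C(C)C)C(C)C)C1(C)C
F3 | step 5 | N,N-dimethyl-2-methylprop-1-en-1-ylideneammonium triflate (tetramethylketeniminium triflate) | CC(C)=C=[N+](C)C.[O-]S(=O)(=O)C(F)(F)F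
F4 | step 5 | racemic N-(3-{[2-bromo-4-methoxy-6-(triisopropylsilyloxy)phenyl]methyl}-2,2-dimethylcyclobutylidene)-N-methylmethanaminium triflate | C[N+](C)=C1CC(Cc2c(Br)cc(OC)cc2O[Si](C(C)C)(C(C)C)C(C)C)C1(C)C.[O-]S(=O)(=O)C(F)(F)F
F5 | step 5 | racemic 3-{[2-bromo-4-methoxy-6-(triisopropylsilyloxy)phenyl]methyl}-2,2-dimethylcyclobutan-1-one | O=C1CC(Cc2c(Br)cc(OC)cc2O[Si](C(C)C)(C(C)C)C(C)C)C1(C)C
F6 | step 5 | (1R,3S)-3-{[2-bromo-4-methoxy-6-(triisopropylsilyloxy)phenyl]methyl}-2,2-dimethylcyclobutan-1-ol | O[C@@H]1C[C@H](Cc2c(Br)cc(OC)cc2O[Si](C(C)C)(C(C)C)C(C)C)C1(C)C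
F7 | step 5 | (1R,3R)-3-{[2-bromo-4-methoxy-6-(triisopropylsilyloxy)phenyl]methyl}-2,2-dimethylcyclobutan-1-ol | O[C@@H]1C[C@@H](Cc2c(Br)cc(OC)cc2O[Si](C(C)C)(C(C)C)C(C)C)C1(C)C
F8 | step 11 | (2S,2aR,7aS)-2-[3,4-bis(tert-butyldimethylsilyloxy)phenyl]-4-methoxy-1,1-dimethyl-3-(prop-2-en-1-yl)-6-(triisopropylsilyloxy)-2,2a,7,7a-tetrahydro-1H-cyclobuta[a]indene | COc1cc(O[Si](C(C)C)(C(C)C)C(C)C)c2c(c1CC=C)[C@@H]1[C@H](C2)C(C)(C)[C@H]1c1ccc(O[Si](C)(C)C(C)(C)C)c(O[Si](C)(C)C(C)(C)C)c1
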